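## Retrosynthetic overview

- The coumarate at O18, the C15 acid and the phenol are unmasked last. The C8(17) exo-methylene and H9 come from a C17 allylic alcohol by reductive 1,3-transposition, H5 from a hydrogenation directed by the C18 hydroxyl, and C12–C15 from a copper-catalysed allylic coupling at C11 with a chiral-pool Grignard reagent.
- This leads back to a 5,8-diene-11,18-diol and its bridging C18–O–C11 lactone. Key disconnection: retro-[4+2] (C9–C10 and C7–C8) to the C18 4-silyloxybut-2-ynoate of a ring-A vinylcyclohexene.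
- Structural feature used: on ring A the oxygen-bearing C18 on C4 and the C10–C9 bond are cis-1,3 (C19 and C20 both lie on the other face), so an ester from O18 to C11 can hold the C8≡C9 ynoate over the C10=C5–C6=C7 diene.
- Ring order: ring A first (from a cyclohexanone keto ester, C4 set by auxiliary-controlled methylation), then ring B together with the temporary seven-membered lactone in one step; the lactone is then opened by reduction.

Key step: step 10

Remark 1: labdane numbering is used for all ring and chain positions (C4 bears C18H2O and C19H3, C10 bears C20H3, C17 is on C8, C11 on C9).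
Remark 2 (assumption): the valine-ester enamine methylation of step 2 is written for the D-auxiliary in toluene/HMPA as giving the (S)-keto ester 6; the facial sense of this method switches with the donor additive and with the auxiliary enantiomer, so one of these switches would be used if the opposite sense resulted.
Remark 3: D-valine tert-butyl ester is sold as its hydrochloride and is free-based before use; (S)-3-bromo-2-methylpropan-1-ol is the commercial bromohydrin derived from the Roche ester.

## Route

Step 1
Reactants: 1 ethyl 2-oxocyclohexane-1-carboxylate; 2 D-valine tert-butyl ester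
Product: 3 ethyl 2-{[(2R)-1-tert-butoxy-3-methyl-1-oxobutan-2-yl]amino}cyclohex-1-ene-1-carboxylate
Conditions: cat. AcOH, toluene, reflux, Dean–Stark
Reagents that add atoms: none
Why: Condensation of the β-keto ester with the primary amine gives the hydrogen-bonded enamino ester (vinylogous carbamate formation), driven by removal of water.

Step 2
Reactants: 3 enamino ester
Product: 6 ethyl (1S)-1-methyl-2-oxocyclohexane-1-carboxylate, via lithiated enamine 4 (not isolated), via C-methylated ketimine 5 (not isolated)
Conditions: LDA, toluene, HMPA (1 equiv), −78 °C; MeI, −78 °C; then 1 M aq. HCl, rt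
Reagents that add atoms: iodomethane CI; water O
Why: Auxiliary-controlled alkylation of a chelated lithium aza-enolate (chiral enamine alkylation): lithium is held between nitrogen and the tert-butyl ester carbonyl, and in toluene/HMPA iodomethane should enter from the Re face to set quaternary C4 as S, after which mild acid hydrolysis of 5 releases the ketone and the auxiliary.

Step 3
Reactants: 6 ethyl (1S)-1-methyl-2-oxocyclohexane-1-carboxylate
Product: 8 ethyl (1S,3RS)-1,3-dimethyl-2-oxocyclohexane-1-carboxylate (epimer mixture at C3), via lithium enolate 7 (not isolated)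
Conditions: LDA, THF, −78 °C; MeI, −78 → 0 °C
Reagents that add atoms: iodomethane CI
Why: Kinetic enolate alkylation can occur only at C3 because C1 is quaternary, and the new centre needs no control since it becomes sp2 in the next step.

Step 4
Reactants: 8 ethyl (1S,3RS)-1,3-dimethyl-2-oxocyclohexane-1-carboxylate
Product: 10 ethyl (1S)-1,3-dimethyl-2-[(trifluoromethanesulfonyl)oxy]cyclohex-2-ene-1-carboxylate, via potassium enolate 9 (not isolated)
Conditions: KHMDS, THF, −78 °C; PhNTf2, −78 °C → rt; cold dilute HCl wash
Reagents that add atoms: N-phenylbis(trifluoromethanesulfonimide) O=S(=O)(N(c1ccccc1)S(=O)(=O)C(F)(F)F)C(F)(F)F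
Why: O-Triflation of the only possible enolate gives the tetrasubstituted enol triflate regiospecifically (enol triflate formation).

Step 5
Reactants: 10 enol triflate
Product: 11 ethyl (1S)-2-ethenyl-1,3-dimethylcyclohex-2-ene-1-carboxylate
Conditions: tributyl(vinyl)stannane, Pd(PPh3)4 (5 mol %), LiCl (3 equiv), THF, reflux
Reagents that add atoms: tributyl(vinyl)stannane C=C[Sn](CCCC)(CCCC)CCCC
Why: Stille coupling of hindered 2,6,6-trisubstituted cyclohexenyl triflates with vinylstannane under Pd(0)/LiCl is established and leaves the ester and the quaternary centre untouched.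

Step 6
Reactants: 11 diene ester
Product: 12 [(1S)-2-ethenyl-1,3-dimethylcyclohex-2-en-1-yl]methanol
Conditions: LiAlH4, Et2O, 0 °C
Reagents that add atoms: none
Why: Hydride reduction of the ester gives the neopentyl C18 alcohol without touching the diene.

Step 7
Reactants: 13 prop-2-yn-1-ol
Product: 14 tert-butyldimethyl(prop-2-yn-1-yloxy)silane
Conditions: TBSCl, imidazole, CH2Cl2, 0 °C → rt
Reagents that add atoms: tert-butyldimethylsilyl chloride CC(C)(C)[Si](C)(C)Cl
Why: Standard silylation of a primary alcohol.

Step 8
Reactants: 14 silyl propargyl ether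
Product: 16 4-[(tert-butyldimethylsilyl)oxy]but-2-ynoic acid, via lithium acetylide 15 (not isolated)
Conditions: n-BuLi, THF, −78 °C; CO2, −78 → 0 °C; cold aq. HCl to pH 3
Reagents that add atoms: carbon dioxide O=C=O
Why: Carboxylation of the lithium acetylide gives the ynoic acid, and the silyl ether survives a brief cold acidification.

Step 9
Reactants: 12 dienyl alcohol; 16 ynoic acid
Product: 17 [(1S)-2-ethenyl-1,3-dimethylcyclohex-2-en-1-yl]methyl 4-[(tert-butyldimethylsilyl)oxy]but-2-ynoate
Conditions: DCC, DMAP (0.1 equiv), CH2Cl2, 0 °C → rt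
Reagents that add atoms: none
Why: Steglich esterification acylates the neopentyl alcohol under neutral conditions that spare the diene and the silyl ether, the low temperature limiting DMAP addition to the ynoate.

Step 10
Reactants: 17 dienyl ynoate
Product: 18 bridged lactone of the 5,8-diene (C11(=O)–O–C18 seven-membered lactone, C17 OTBS, C20 cis to C19 and on the face opposite the lactone bridge)
Conditions: 1,2-dichlorobenzene (0.005 M, degassed), BHT (0.1 equiv), 180 °C, sealed tube
Reagents that add atoms: none
Why: Proposed new method: a thermal, concerted but asynchronous [4+2] cycloaddition in which the ynoate carbon C9 bonds to the methylated diene terminus C10 and C8 bonds to C7, the ester of the dienophile serving at the same time as the tether from C18; the closest known reactions are the intermolecular cycloadditions of 1,3,3-trisubstituted 2-vinylcyclohexenes with acetylenic esters, ester-tethered intramolecular Diels–Alder reactions of alkynoates, and type-2 intramolecular Diels–Alder reactions of alkynes that give bridgehead dienes, but a bridging seven-membered lactone tether on such a diene has not been shown. Ring B closes as a cyclohexa-1,4-diene (C5=C6, C8=C9) through the two new σ bonds. The seven-membered lactone C4–C18–O–C11–C9–C10–C5 closes through the same C9–C10 bond with the tether anchored beside the internal diene carbon C5 (type-2 arrangement), which makes C5 and C9 bridgeheads of a bicyclo[4.3.1] unit with twisted alkenes; the early transition state of an alkyne cycloaddition should feel only part of this strain and the reaction stays strongly exothermic. The new quaternary centre C10 is controlled by C4: the four-atom tether (C4, C18, O, C11) lets C9 reach C10 only on the ring-A face that carries C18, so C20 should end up cis to C19. The selectivities needed are regiochemistry and π-face: the tether is too short to deliver C9 to C7, and the same orientation is the electronically preferred one (ester-bearing carbon to the substituted terminus). High dilution and BHT suppress intermolecular cycloaddition and radical polymerisation, and the cisoid ester rotamer needed for closure is the reason for the high temperature.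

Step 11
Reactants: 18 bridged lactone
Product: 19 5,8-diene-11,18-diol with C17 OTBS
Conditions: DIBAL-H (4 equiv), CH2Cl2, −78 → 0 °C; Rochelle salt
Reagents that add atoms: none
Why: DIBAL-H reduces the strained conjugated lactone in the 1,2-sense to the allylic C11 alcohol and frees the C18 alcohol, releasing the bridge strain and leaving the silyl ether.

Step 12
Reactants: 19 diol
Product: 20 11-chloro-5,8-dien-18-ol with C17 OTBS
Conditions: NCS, Me2S, CH2Cl2, −20 → 0 °C
Reagents that add atoms: N-chlorosuccinimide O=C1CCC(=O)N1Cl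
Why: Corey–Kim halogenation converts only the allylic C11 hydroxyl into the chloride, because the alkoxysulfonium ion of the neopentyl C18 hydroxyl cannot be displaced and returns the alcohol on work-up.

Step 13
Reactants: 21 (2S)-3-bromo-2-methylpropan-1-ol
Product: 22 [(2S)-3-bromo-2-methylpropoxy](tert-butyl)dimethylsilane
Conditions: TBSCl, imidazole, DMF, 0 °C → rt
Reagents that add atoms: tert-butyldimethylsilyl chloride CC(C)(C)[Si](C)(C)Cl
Why: Standard silylation of a primary alcohol, which protects the future C12 oxygen.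

Step 14
Reactants: 22 silyl ether bromide
Product: 24 (3R)-4-[(tert-butyldimethylsilyl)oxy]-3-methylbutan-1-ol, via Grignard reagent 23 (not isolated)
Conditions: Mg, THF, reflux; paraformaldehyde, 0 °C → rt; aq. NH4Cl
Reagents that add atoms: formaldehyde (as paraformaldehyde) C=O
Why: Grignard addition to formaldehyde adds C15 without involving the stereocentre, and the γ-silyloxy Grignard reagent has no β-leaving group.

Step 15
Reactants: 24 homologated alcohol
Product: 26 tert-butyl{(2R)-4-[(4-methoxybenzyl)oxy]-2-methylbutoxy}dimethylsilane, via sodium alkoxide 25 (not isolated)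
Conditions: NaH, THF/DMF, 0 °C; PMBCl, Bu4NI (cat.), 0 °C → rt
Reagents that add atoms: 4-methoxybenzyl chloride COc1ccc(CCl)cc1
Why: Williamson etherification of the primary alkoxide protects the C15 oxygen as an ether that survives Grignard chemistry and is removable by oxidation.

Step 16
Reactants: 26 PMB/TBS diether
Product: 27 (2R)-4-[(4-methoxybenzyl)oxy]-2-methylbutan-1-ol
Conditions: TBAF, THF, 0 °C → rt
Reagents that add atoms: none
Why: Fluoride cleaves the primary silyl ether and leaves the PMB ether.

Step 17
Reactants: 27 alcohol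
Product: 28 1-{[(3R)-4-bromo-3-methylbutoxy]methyl}-4-methoxybenzene
Conditions: CBr4, PPh3, CH2Cl2, 0 °C
Reagents that add atoms: tetrabromomethane BrC(Br)(Br)Br
Why: Appel bromination converts the primary alcohol to the bromide under neutral conditions without touching the adjacent stereocentre.

Step 18
Reactants: 20 allylic chloride; 28 side-chain bromide
Product: 30 (13S)-15-[(4-methoxybenzyl)oxy]-17-[(tert-butyldimethylsilyl)oxy]-ent-labda-5,8-dien-18-ol, via Grignard reagent 29 (not isolated)
Conditions: 28, Mg, THF, 40 °C; separately 20, i-PrMgCl (1.0 equiv), THF, −78 °C; then 29 (1.6 equiv), Li2CuCl4 (5 mol %), −78 → 0 °C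
Reagents that add atoms: none
Why: Copper-catalysed Grignard coupling with a primary allylic chloride (Kochi-type) should go by direct substitution at C11 because the SN2′ path would have to build a quaternary centre at C8; C13 comes unchanged from 28 and is called S only because the CIP priorities change.

Step 19
Reactants: 30 coupled 5,8-diene
Product: 31 (13S)-15-[(4-methoxybenzyl)oxy]-17-[(tert-butyldimethylsilyl)oxy]-ent-labd-8-en-18-ol (H5 trans to C20)
Conditions: [Ir(cod)(PCy3)(py)]PF6 (5 mol %), H2 (1 atm), CH2Cl2, 0 °C → rt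
Reagents that add atoms: none
Why: Hydroxyl-directed hydrogenation with Crabtree's catalyst: the homoallylic C18 hydroxyl binds iridium and delivers H2 to the face of C5=C6 that carries C18, which is also the face opposite the C19 and C20 methyls, so H5 should end up trans to C20, while the tetrasubstituted C8=C9 alkene remote from the hydroxyl is left.

Step 20
Reactants: 32 p-coumaric acid
Product: 34 (E)-3-{4-[(tert-butyldimethylsilyl)oxy]phenyl}prop-2-enoic acid, via bis-silylated coumarate 33 (not isolated)
Conditions: TBSCl (2.3 equiv), imidazole, DMF, rt; then AcOH/THF/H2O (3:1:1), rt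
Reagents that add atoms: tert-butyldimethylsilyl chloride CC(C)(C)[Si](C)(C)Cl
Why: Silylation of both acidic groups followed by selective hydrolysis of the labile silyl ester leaves the aryl silyl ether and the E-alkene.

Step 21
Reactants: 31 C18 alcohol; 34 silyl-protected coumaric acid
Product: 35 18-O-[(E)-4-(tert-butyldimethylsilyloxy)cinnamoyl] ester of 31
Conditions: DCC, DMAP (0.3 equiv), CH2Cl2, rt
Reagents that add atoms: none
Why: Steglich esterification of the equatorial neopentyl C18 alcohol, the only free hydroxyl in 31.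

Step 22
Reactants: 35 fully protected ester
Product: 36 C17 allylic alcohol (C8=C9 alkene, C18 coumarate with aryl OTBS, C15 OPMB)
Conditions: PPTS (0.3 equiv), MeOH/CH2Cl2 (1:1), rt
Reagents that add atoms: none
Why: Acid-catalysed methanolysis removes the primary alkyl silyl ether, while the aryl silyl ether, the PMB ether and the cinnamate are stable to these conditions.

Step 23
Reactants: 36 C17 allylic alcohol
Product: 39 (13S)-15-[(4-methoxybenzyl)oxy]-ent-labd-8(17)-en-18-yl (E)-3-{4-[(tert-butyldimethylsilyl)oxy]phenyl}prop-2-enoate, via N-allyl sulfonylhydrazine 37 (not isolated), via allylic diazene 38 (not isolated)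
Conditions: 2-nitrobenzenesulfonylhydrazide, PPh3, DEAD, N-methylmorpholine, −30 °C; then rt
Reagents that add atoms: none
Why: Myers reductive 1,3-transposition: Mitsunobu N-alkylation of the sulfonylhydrazide at C17, loss of sulfinic acid to the allylic diazene and retro-ene loss of N2 move the alkene to C8=C17 and transfer hydrogen to C9 on the face opposite the axial C20 methyl, which should place H9 axial and C11 equatorial (9R).

Step 24
Reactants: 39 exo-methylene PMB ether
Product: 40 the corresponding C15 primary alcohol
Conditions: DDQ, CH2Cl2/pH 7 buffer (10:1), 0 °C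
Reagents that add atoms: none
Why: Oxidative PMB cleavage with DDQ is selective for the electron-rich benzyl ether over the silyl-protected cinnamate and the 1,1-disubstituted alkene.

Step 25
Reactants: 40 C15 alcohol
Product: 42 (13S)-18-{[(E)-4-(tert-butyldimethylsilyloxy)cinnamoyl]oxy}-ent-labd-8(17)-en-15-oic acid, via C15 aldehyde 41 (not isolated)
Conditions: TEMPO (0.2 equiv), PhI(OAc)2 (2.5 equiv), MeCN/H2O (1:1), rt
Reagents that add atoms: water O
Why: TEMPO/PhI(OAc)2 oxidation in aqueous acetonitrile takes the primary alcohol through the aldehyde and its hydrate to the acid without affecting the alkenes or the aryl silyl ether.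

Step 26
Reactants: 42 silyl-protected acid
Product: 43 target, (4S,5S,9R,10S,13S)-18-[(E)-4-hydroxycinnamoyloxy]-ent-labd-8(17)-en-15-oic acid
Conditions: TBAF/AcOH (1:1, 2.2 equiv), THF, 0 °C
Reagents that add atoms: none
Why: Buffered fluoride cleaves the aryl silyl ether under conditions too mild to hydrolyse the cinnamate ester or isomerise the exocyclic alkene.

## Compound list

1 | ethyl 2-oxocyclohexane-1-carboxylate | CCOC(=O)C1CCCCC1=O | starting material
2 | D-valine tert-butyl ester | CC(C)[C@@H](N)C(=O)OC(C)(C)C | starting material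
3 | ethyl 2-{[(2R)-1-tert-butoxy-3-methyl-1-oxobutan-2-yl]amino}cyclohex-1-ene-1-carboxylate | CCOC(=O)C1=C(N[C@H](C(C)C)C(=O)OC(C)(C)C)CCCC1 | intermediate
4 | N-lithio derivative of 3 (lithium aza-enolate) | CCOC(=O)C1=C(N([Li])[C@H](C(C)C)C(=O)OC(C)(C)C)CCCC1 | intermediate
5 | ethyl (1S)-2-{[(2R)-1-tert-butoxy-3-methyl-1-oxobutan-2-yl]imino}-1-methylcyclohexane-1-carboxylate | CC(C)[C@H](C(=O)OC(C)(C)C)N=C1[C@@](C)(C(=O)OCC)CCCC1 | intermediate
6 | ethyl (1S)-1-methyl-2-oxocyclohexane-1-carboxylate | O=C1[C@@](C)(C(=O)OCC)CCCC1 | intermediate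
7 | lithium enolate of 6 (C2–OLi, C2=C3) | [Li]OC=1[C@@](C)(C(=O)OCC)CCCC=1 | intermediate
8 | ethyl (1S,3RS)-1,3-dimethyl-2-oxocyclohexane-1-carboxylate | O=C1[C@@](C)(C(=O)OCC)CCCC1C | intermediate
9 | potassium enolate of 8 (C2–OK, C2=C3) | [K]OC=1[C@@](C)(C(=O)OCC)CCCC=1C | intermediate
10 | ethyl (1S)-1,3-dimethyl-2-[(trifluoromethanesulfonyl)oxy]cyclohex-2-ene-1-carboxylate | O=S(=O)(OC=1[C@@](C)(C(=O)OCC)CCCC=1C)C(F)(F)F | intermediate
11 | ethyl (1S)-2-ethenyl-1,3-dimethylcyclohex-2-ene-1-carboxylate | C=CC=1[C@@](C)(C(=O)OCC)CCCC=1C | intermediate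
12 | [(1S)-2-ethenyl-1,3-dimethylcyclohex-2-en-1-yl]methanol | C=CC=1[C@@](C)(CO)CCCC=1C | intermediate
13 | prop-2-yn-1-ol | C#CCO | starting material
14 | tert-butyldimethyl(prop-2-yn-1-yloxy)silane | C#CCO[Si](C)(C)C(C)(C)C | intermediate
15 | lithium acetylide of 14 | [Li]C#CCO[Si](C)(C)C(C)(C)C | intermediate
16 | 4-[(tert-butyldimethylsilyl)oxy]but-2-ynoic acid | OC(=O)C#CCO[Si](C)(C)C(C)(C)C | intermediate
17 | [(1S)-2-ethenyl-1,3-dimethylcyclohex-2-en-1-yl]methyl 4-[(tert-butyldimethylsilyl)oxy]but-2-ynoate | C=CC=1[C@@](C)(COC(=O)C#CCO[Si](C)(C)C(C)(C)C)CCCC=1C | intermediate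
18 | bridged 11,18-lactone of the 5,8-diene, C17 OTBS (C20 cis to C19, opposite the lactone bridge) | CC(C)(C)[Si](C)(C)OCC=1CC=C2[C@@](C)(COC(=O)C=13)CCC[C@]23C | intermediate
19 | 5,8-diene-11,18-diol, C17 OTBS (C19 and C20 cis, C18 trans to them) | CC(C)(C)[Si](C)(C)OCC=1CC=C2[C@@](C)(CO)CCC[C@@]2(C)C=1CO | intermediate
20 | 11-chloro-5,8-dien-18-ol, C17 OTBS | CC(C)(C)[Si](C)(C)OCC=1CC=C2[C@@](C)(CO)CCC[C@@]2(C)C=1CCl | intermediate
21 | (2S)-3-bromo-2-methylpropan-1-ol | OC[C@H](C)CBr | starting material
22 | [(2S)-3-bromo-2-methylpropoxy](tert-butyl)dimethylsilane | CC(C)(C)[Si](C)(C)OC[C@H](C)CBr | intermediate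
23 | Grignard reagent of 22 | CC(C)(C)[Si](C)(C)OC[C@H](C)C[Mg]Br | intermediate
24 | (3R)-4-[(tert-butyldimethylsilyl)oxy]-3-methylbutan-1-ol | CC(C)(C)[Si](C)(C)OC[C@H](C)CCO | intermediate
25 | sodium alkoxide of 24 | CC(C)(C)[Si](C)(C)OC[C@H](C)CCO[Na] | intermediate
26 | tert-butyl{(2R)-4-[(4-methoxybenzyl)oxy]-2-methylbutoxy}dimethylsilane | CC(C)(C)[Si](C)(C)OC[C@H](C)CCOCc1ccc(OC)cc1 | intermediate
27 | (2R)-4-[(4-methoxybenzyl)oxy]-2-methylbutan-1-ol | OC[C@H](C)CCOCc1ccc(OC)cc1 | intermediate
28 | 1-{[(3R)-4-bromo-3-methylbutoxy]methyl}-4-methoxybenzene | BrC[C@H](C)CCOCc1ccc(OC)cc1 | intermediate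
29 | Grignard reagent of 28 | Br[Mg]C[C@H](C)CCOCc1ccc(OC)cc1 | intermediate
30 | (13S)-15-[(4-methoxybenzyl)oxy]-17-[(tert-butyldimethylsilyl)oxy]-ent-labda-5,8-dien-18-ol | CC(C)(C)[Si](C)(C)OCC=1CC=C2[C@@](C)(CO)CCC[C@@]2(C)C=1CC[C@H](C)CCOCc3ccc(OC)cc3 | intermediate
31 | (13S)-15-[(4-methoxybenzyl)oxy]-17-[(tert-butyldimethylsilyl)oxy]-ent-labd-8-en-18-ol (H5 trans to C20) | CC(C)(C)[Si](C)(C)OCC=1CC[C@@H]2[C@@](C)(CO)CCC[C@@]2(C)C=1CC[C@H](C)CCOCc3ccc(OC)cc3 | intermediate
32 | p-coumaric acid, (E)-3-(4-hydroxyphenyl)prop-2-enoic acid | OC(=O)/C=C/c1ccc(O)cc1 | starting material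
33 | tert-butyldimethylsilyl (E)-3-{4-[(tert-butyldimethylsilyl)oxy]phenyl}prop-2-enoate | CC(C)(C)[Si](C)(C)OC(=O)/C=C/c1ccc(O[Si](C)(C)C(C)(C)C)cc1 | intermediate
34 | (E)-3-{4-[(tert-butyldimethylsilyl)oxy]phenyl}prop-2-enoic acid | OC(=O)/C=C/c1ccc(O[Si](C)(C)C(C)(C)C)cc1 | intermediate
35 | 18-O-[(E)-4-(tert-butyldimethylsilyloxy)cinnamoyl] ester of 31 | CC(C)(C)[Si](C)(C)OCC=1CC[C@@H]2[C@@](C)(COC(=O)/C=C/c3ccc(O[Si](C)(C)C(C)(C)C)cc3)CCC[C@@]2(C)C=1CC[C@H](C)CCOCc4ccc(OC)cc4 | intermediate
36 | C17 allylic alcohol from 35 (C8=C9, 18-coumarate with aryl OTBS, 15-OPMB) | OCC=1CC[C@@H]2[C@@](C)(COC(=O)/C=C/c3ccc(O[Si](C)(C)C(C)(C)C)cc3)CCC[C@@]2(C)C=1CC[C@H](C)CCOCc4ccc(OC)cc4 | intermediate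
37 | N-(C17-allyl)-N-(2-nitrobenzenesulfonyl)hydrazine from 36 | NN(CC=1CC[C@@H]2[C@@](C)(COC(=O)/C=C/c3ccc(O[Si](C)(C)C(C)(C)C)cc3)CCC[C@@]2(C)C=1CC[C@H](C)CCOCc4ccc(OC)cc4)S(=O)(=O)c5ccccc5[N+](=O)[O-] | intermediate
38 | C17 allylic diazene | N=NCC=1CC[C@@H]2[C@@](C)(COC(=O)/C=C/c3ccc(O[Si](C)(C)C(C)(C)C)cc3)CCC[C@@]2(C)C=1CC[C@H](C)CCOCc4ccc(OC)cc4 | intermediate
39 | (13S)-15-[(4-methoxybenzyl)oxy]-ent-labd-8(17)-en-18-yl (E)-3-{4-[(tert-butyldimethylsilyl)oxy]phenyl}prop-2-enoate (4S,5S,9R,10S) | C=C1CC[C@@H]2[C@@](C)(COC(=O)/C=C/c3ccc(O[Si](C)(C)C(C)(C)C)cc3)CCC[C@@]2(C)[C@@H]1CC[C@H](C)CCOCc4ccc(OC)cc4 | intermediate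
40 | (13S)-15-hydroxy-ent-labd-8(17)-en-18-yl (E)-3-{4-[(tert-butyldimethylsilyl)oxy]phenyl}prop-2-enoate | C=C1CC[C@@H]2[C@@](C)(COC(=O)/C=C/c3ccc(O[Si](C)(C)C(C)(C)C)cc3)CCC[C@@]2(C)[C@@H]1CC[C@H](C)CCO | intermediate
41 | the corresponding C15 aldehyde | C=C1CC[C@@H]2[C@@](C)(COC(=O)/C=C/c3ccc(O[Si](C)(C)C(C)(C)C)cc3)CCC[C@@]2(C)[C@@H]1CC[C@H](C)CC=O | intermediate
42 | (13S)-18-{[(E)-4-(tert-butyldimethylsilyloxy)cinnamoyl]oxy}-ent-labd-8(17)-en-15-oic acid | C=C1CC[C@@H]2[C@@](C)(COC(=O)/C=C/c3ccc(O[Si](C)(C)C(C)(C)C)cc3)CCC[C@@]2(C)[C@@H]1CC[C@H](C)CC(=O)O | intermediate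
43 | (4S,5S,9R,10S,13S)-18-[(E)-4-hydroxycinnamoyloxy]-ent-labd-8(17)-en-15-oic acid (CNP0389065.1) | C=C1CC[C@@H]2[C@@](C)(COC(=O)/C=C/c3ccc(O)cc3)CCC[C@@]2(C)[C@@H]1CC[C@H](C)CC(=O)O | target

## Step count

Total steps: 26. Longest linear sequence: 18 steps (steps 1–6, 9–12, 18, 19, 21–26).

## Steps most likely to fail

**Step 10 (intramolecular Diels–Alder).** The bridged transition state may be too strained, or too rarely populated because closure needs the cisoid ester rotamer. At the temperature required, a [1,5]-hydrogen shift from C20 to C7 in the Z-methyl diene, intermolecular cycloaddition or thermal decomposition could then take over.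
Fallback (known chemistry), setting out from 12 and 16 and returning at 19: acid 16 is methylated (MeI, K2CO3, DMF) to methyl 4-[(tert-butyldimethylsilyl)oxy]but-2-ynoate F1. Dienol 12 and F1 are heated neat at 110–130 °C, the established intermolecular cycloaddition of this diene class with acetylenic esters, in which the ester-bearing carbon adds to the substituted terminus C10. Facial control is given up, so both C10 epimers are expected. The epimer with C9 syn to C18, the hydroxy methyl ester F2, is separated by chromatography from its C10 epimer F3. DIBAL-H reduction of F2 gives diol 19.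

**Step 19 (directed hydrogenation).** The iridium hydride may isomerise the skipped 5,8-diene into conjugation, the tetrasubstituted C8=C9 alkene may be partly reduced, or the hydroxyl may fail to bind and facial control may be lost.
Fallback, from 30 directly to 31: radical hydrogen-atom-transfer hydrogenation (Mn(dpm)3 cat., PhSiH3, tert-butyl hydroperoxide, i-PrOH, rt). Hydrogen-atom transfer to C6 gives the tertiary C5 radical, which is reduced from the face opposite C20 to give the thermodynamically preferred trans ring fusion without any coordination to the catalyst; the more hindered tetrasubstituted alkene should react more slowly. No new compound is involved.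

**Step 23 (reductive transposition).** Mitsunobu substitution at the hindered C17 carbinol may be incomplete, or the diazene may fragment without clean hydrogen transfer to the correct face of C9.
Fallback, from 36 back to 39: alcohol 36 is converted (ClCO2Me, pyridine, CH2Cl2, 0 °C) into the C17 allylic methyl carbonate F4. Palladium-catalysed formate reduction (Pd(OAc)2, PBu3, HCO2H/Et3N, THF, 40 °C) then gives the π-allyl complex on the face opposite C20 and delivers hydride from palladium to the more substituted terminus C9, which should give the exocyclic C8=C17 alkene and the same H9 configuration as in 39.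

## Further compounds

F1 | step 10 | methyl 4-[(tert-butyldimethylsilyl)oxy]but-2-ynoate | COC(=O)C#CCO[Si](C)(C)C(C)(C)C
F2 | step 10 | methyl ester at C11 of the 5,8-dien-18-ol, C17 OTBS (C9 syn to C18) | CC(C)(C)[Si](C)(C)OCC=1CC=C2[C@@](C)(CO)CCC[C@@]2(C)C=1C(=O)OC
F3 | step 10 | C10 epimer of F2 | CC(C)(C)[Si](C)(C)OCC=1CC=C2[C@@](C)(CO)CCC[C@]2(C)C=1C(=O)OC
F0 | step 19 | none | none
F4 | step 23 | C17 allylic methyl carbonate of 36 | COC(=O)OCC=1CC[C@@H]2[C@@](C)(COC(=O)/C=C/c3ccc(O[Si](C)(C)C(C)(C)C)cc3)CCC[C@@]2(C)C=1CC[C@H](C)CCOCc4ccc(OC)cc4
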